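## Retrosynthetic overview

1. The target comes from its ring-B aldehyde. CHO → CO2H is done last, so the decarboxylation-prone salicylic acid appears only in a cold final step.
2. Key disconnection: the diaryl ether C–O bond. It is made by direct C–H/O–H coupling of 2-heptyl-4-methoxybenzoic acid (its CO2H directs) with the 4-OH of 2-heptyl-4,6-dihydroxy-3-methoxybenzaldehyde.
3. The ring-A acid comes from 4-methoxy-2-methylbenzoic acid and 1-bromohexane by lateral lithiation.
4. The ring-B phenol comes from 2,4,5-trimethoxybenzaldehyde and 1-iodoheptane by directed ortho-metalation, then ortho/para-selective O-demethylation.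
5. No ring is built, since both benzene rings are bought. The plan is convergent: 1 step plus 2 steps, then 2 steps.

Assumption: the target has no stereocentre, no stable stereogenic axis and no C=C isomerism. It is one achiral compound, so no step needs stereocontrol.

## Route

Step 1
Reactants: 1 4-methoxy-2-methylbenzoic acid; 2 1-bromohexane
Product: 4 2-heptyl-4-methoxybenzoic acid, via dilithio dianion 3 (not isolated)
Conditions: LDA (2.2 equiv), THF, −78 → 0 °C; 2 (1.1 equiv), −78 °C → rt; 1 M HCl
Reagents that add atoms: 1-bromohexane (= reactant 2), CCCCCCBr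
Why: This is a lateral (benzylic) lithiation of an o-toluic acid, in which the lithium carboxylate directs the second deprotonation to the ortho methyl group and the dianion is C-alkylated by the primary bromide (SN2); no stereocentre is formed.

Step 2
Reactants: 5 2,4,5-trimethoxybenzaldehyde; 6 1-iodoheptane
Product: 10 2-heptyl-3,4,6-trimethoxybenzaldehyde, via lithium α-amino alkoxide 7 (not isolated), via 6-lithio α-amino alkoxide 8 (not isolated), via 6-heptyl α-amino alkoxide 9 (not isolated)
Conditions: MeNHCH2CH2NMe2 (1.1 equiv), n-BuLi (1.05 equiv), THF, −20 °C; 5; n-BuLi (2.5 equiv), −20 → 0 °C; 6 (4 equiv), DMPU, −40 °C → rt; 1 M HCl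
Reagents that add atoms: 1-iodoheptane (= reactant 6), CCCCCCCI
Why: This is a directed ortho-metalation through an in situ α-amino alkoxide (Comins protocol), in which C6 lies between the chelating amino alkoxide and the 5-OMe and is therefore lithiated in preference to C3, the aryllithium is alkylated by the primary iodide (SN2), and acid work-up returns the aldehyde and erases the transient racemic carbinolamine carbon.

Step 3
Reactants: 10 2-heptyl-3,4,6-trimethoxybenzaldehyde
Product: 12 2-heptyl-4,6-dihydroxy-3-methoxybenzaldehyde, via bis(dichloroaluminium) phenoxide 11 (not isolated)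
Conditions: AlCl3 (5 equiv), CH2Cl2, 0 °C → rt, 16 h; ice, 1 M HCl
Reagents that add atoms: none
Why: This is a Lewis-acid aryl methyl ether cleavage, in which carbonyl-bound AlCl3 activates the chelating ortho-OMe and the vinylogous-ester para-OMe for chloride attack at methyl (the selectivity recalled for the parent 2,4,5-trimethoxybenzaldehyde), while the OMe meta to CHO is not activated and stays.

Step 4
Reactants: 4 2-heptyl-4-methoxybenzoic acid (1.5 equiv); 12 2-heptyl-4,6-dihydroxy-3-methoxybenzaldehyde
Product: 14 2-(4-formyl-3-heptyl-5-hydroxy-2-methoxyphenoxy)-6-heptyl-4-methoxybenzoic acid, via mixed copper(II) carboxylate–aryloxide 13 (not isolated)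
Conditions: Cu(OAc)2 (3.0 equiv), CsOPiv (30 mol %), pyridine–DMSO 1:4, 4 Å MS, N2, 105 °C, 24 h; 1 M HCl/EDTA
Reagents that add atoms: none
Why: Proposed new method: a free-carboxylate-directed, carboxyl-retaining dehydrogenative ortho C–H/O–H coupling of a benzoic acid with a phenol, in which ligand exchange puts the carboxylate of 4 and the more acidic 4-O of 12 on one Cu(II) centre (13), carboxylate-assisted concerted metalation–deprotonation at the only free ortho C–H gives a five-membered cupracycle, a second Cu(II) oxidises it to an aryl–Cu(III) aryloxide, and C–O reductive elimination forms the ether; the 2-OH stays locked in its chelate with CHO (ortho-carbonyl phenols are poor O-arylation partners, and the extra Cu covers this sequestration), and silver-free conditions at 105 °C under N2 should hold back protodecarboxylation and aldehyde oxidation; the closest known reaction types are the Cu-mediated ortho C–H aryloxylation of benzamides carrying N,N-bidentate auxiliaries and the carboxylate-directed Cu/Ag ortho-alkoxylation that loses CO2.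

Step 5
Reactants: 14 2-(4-formyl-3-heptyl-5-hydroxy-2-methoxyphenoxy)-6-heptyl-4-methoxybenzoic acid
Product: 15 2-(4-carboxy-3-heptyl-5-hydroxy-2-methoxyphenoxy)-6-heptyl-4-methoxybenzoic acid (target)
Conditions: NaClO2 (2 equiv), H2NSO3H (3 equiv), THF–H2O, 0 °C → rt; cold work-up at pH 3
Reagents that add atoms: sodium chlorite, [Na+].[O-]Cl=O
Why: This is a Lindgren–Pinnick chlorite oxidation, in which chlorous acid converts the hindered, hydrogen-bonded salicylaldehyde into the acid without touching the phenol or the ethers, sulfamic acid traps HOCl before it can chlorinate the electron-rich rings, and the low temperature avoids decarboxylation.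

## Compound list

| No. | Name | SMILES | Role |
|---|---|---|---|
| 1 | 4-methoxy-2-methylbenzoic acid | Cc1cc(OC)ccc1C(=O)O | starting material |
| 2 | 1-bromohexane | CCCCCCBr | starting material |
| 3 | lithium 2-(lithiomethyl)-4-methoxybenzoate (dilithio dianion) | [Li]Cc1cc(OC)ccc1C(=O)O[Li] | intermediate |
| 4 | 2-heptyl-4-methoxybenzoic acid | CCCCCCCc1cc(OC)ccc1C(=O)O | intermediate |
| 5 | 2,4,5-trimethoxybenzaldehyde | COc1cc(OC)c(C=O)cc1OC | starting material |
| 6 | 1-iodoheptane | CCCCCCCI | starting material |
| 7 | lithium α-amino alkoxide of 5 with lithium N,N,N'-trimethylethylenediamide (racemic, transient) | [Li]OC(N(C)CCN(C)C)c1cc(OC)c(OC)cc1OC | intermediate |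
| 8 | 6-lithio derivative of 7 | [Li]OC(N(C)CCN(C)C)c1c([Li])c(OC)c(OC)cc1OC | intermediate |
| 9 | 6-heptyl derivative of 7 | [Li]OC(N(C)CCN(C)C)c1c(CCCCCCC)c(OC)c(OC)cc1OC | intermediate |
| 10 | 2-heptyl-3,4,6-trimethoxybenzaldehyde | CCCCCCCc1c(C=O)c(OC)cc(OC)c1OC | intermediate |
| 11 | 4,6-bis(dichloroaluminiooxy)-2-heptyl-3-methoxybenzaldehyde | CCCCCCCc1c(C=O)c(O[Al](Cl)Cl)cc(O[Al](Cl)Cl)c1OC | intermediate |
| 12 | 2-heptyl-4,6-dihydroxy-3-methoxybenzaldehyde | CCCCCCCc1c(C=O)c(O)cc(O)c1OC | intermediate |
| 13 | copper(II) (2-heptyl-4-methoxybenzoate)(4-formyl-3-heptyl-5-hydroxy-2-methoxyphenoxide) | CCCCCCCc1cc(OC)ccc1C(=O)O[Cu]Oc1cc(O)c(C=O)c(CCCCCCC)c1OC | intermediate |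
| 14 | 2-(4-formyl-3-heptyl-5-hydroxy-2-methoxyphenoxy)-6-heptyl-4-methoxybenzoic acid | CCCCCCCc1cc(OC)cc(Oc2cc(O)c(C=O)c(CCCCCCC)c2OC)c1C(=O)O | intermediate |
| 15 | 2-(4-carboxy-3-heptyl-5-hydroxy-2-methoxyphenoxy)-6-heptyl-4-methoxybenzoic acid (achiral) | CCCCCCCc1cc(OC)cc(Oc2cc(O)c(C(=O)O)c(CCCCCCC)c2OC)c1C(=O)O | target |

## Step count and risks

Total step count: 5.
Longest linear sequence: 4 (5 → 10 → 12 → 14 → 15).

**Step 4 (the proposed new step).**
- Risks: a monodentate carboxylate may not support cupration at 105 °C, the di-ortho-substituted product may lose CO2, and the salicylaldehyde unit of 12 may tie up copper.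
- Fallback (known chemistry): it sets out from 4.
- A carboxylate-directed Cp*Ir(III)-catalysed ortho C–H iodination (NIS, HFIP, rt) has only one ortho position free. Electrophilic iodination ortho to the OMe is the side reaction to watch. This gives 2-heptyl-6-iodo-4-methoxybenzoic acid F4.
- The ortho-carboxylate-accelerated Ullmann ether synthesis of F4 with phenol 12 (CuI 10 mol %, N,N-dimethylglycine, Cs2CO3, dioxane, 90 °C) comes back to the route at 14. The cost is one extra step.

**Step 2.**
- Risk: the doubly flanked aryllithium 8 may react sluggishly with a C7 iodide, and the excess n-BuLi consumes electrophile.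
- Fallback: it sets out from 8 and replaces the SN2 alkylation by cross-coupling.
- Compound 8 is quenched with I2 and worked up with acid to give 2-iodo-3,4,6-trimethoxybenzaldehyde F1.
- 1-Heptene is hydroborated with 9-BBN-H to give B-heptyl-9-borabicyclo[3.3.1]nonane F2.
- A B-alkyl Suzuki–Miyaura coupling of F1 with F2 (PdCl2(dppf), K3PO4, THF–DMF–H2O, 60 °C) comes back at 10.

**Step 3.**
- Risk: the remaining OMe sits between the heptyl chain and another oxygen and is twisted out of plane, so AlCl3 may attack it as well.
- Fallback: it sets out from 10 and splits the job between two mechanisms that do not rely on Lewis-acid site preference at that oxygen.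
- BCl3 (1.1 equiv, CH2Cl2, −78 → 0 °C) removes only the carbonyl-chelating methyl and gives 2-heptyl-6-hydroxy-3,4-dimethoxybenzaldehyde F3.
- NaSEt (DMF, 110 °C) then demethylates by SN2 at methyl. This step is governed by leaving-group ability, so the OMe para to CHO is cleaved. The route is rejoined at 12.

## Further compounds

F1 | step 2 | 2-iodo-3,4,6-trimethoxybenzaldehyde | COc1cc(OC)c(C=O)c(I)c1OC
F2 | step 2 | B-heptyl-9-borabicyclo[3.3.1]nonane | CCCCCCCB1C2CCCC1CCC2
F3 | step 3 | 2-heptyl-6-hydroxy-3,4-dimethoxybenzaldehyde | CCCCCCCc1c(C=O)c(O)cc(OC)c1OC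
F4 | step 4 | 2-heptyl-6-iodo-4-methoxybenzoic acid | CCCCCCCc1cc(OC)cc(I)c1C(=O)O
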